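**Plan**

- Locants: bicycle = 2-oxabicyclo[2.2.2]octane with C1 (O–CH bridgehead), O2, C3 (lactone C=O), C4 (quaternary bridgehead), C5 (spiro carbon, also C2' of the oxane), C6, C7, C8 (ketone); oxane = O1', C3'–C6'.
- Enabling feature: C5 is a tertiary ether carbon bonded to O1' and to C3', and C3' lies α to the oxygenated C4'. C5 is therefore a ketone carbon in disguise and C3'=C4' can be an enol silane, so one closure of a C5 oxocarbenium ion makes the C5–C3' bond, the oxane ring and the quaternary spiro centre.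
- Cuts: C8=O back to C8–OSi and 4'-OAc back to the 4'-ketone; then C5–C3' together with C5–O1' (bicyclic C5 ketone + six-carbon hydroxy enol silane); then C4–C8 (aldol); then O2–C3 (lactone from an acyl oxazolidinone) and C6–C1 (anti aldol).
- Ring order forward: δ-lactone, then the carbocycle that completes the bicycle (C4–C8), then the oxane (key step), then the functional-group endgame.
- Stereochemistry: C6 and C1 from a β-ketoimide anti aldol matched with the (R)-Roche aldehyde (C7); C4 from the bicycle geometry; C5' and C6' from (R)-3-hydroxybutanoate by anti methylation; C5 and C3' from the chair of the key closure; C4' from equatorial hydride delivery.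

Key step: step 13

Assumption: the (E)-boron enolate of 10 is taken to add with the 2,4-anti-4,5-anti sense established for this class of β-ketoimide, so that the (2R)-imide gives (4S,5S) in 14; compounds 1, 7, 8 and 11 are taken as commercial.

Step 1
Reactants: 1 methyl (3R)-3-hydroxybutanoate
Product: 2 methyl (2R,3R)-3-hydroxy-2-methylbutanoate
Conditions: LiN(i-Pr)2 (2.2 equiv), THF, −78 to −20 °C; MeI, DMPU, −78 to 0 °C; aqueous quench
Reagents that add atoms: iodomethane, CI
Why: Fráter–Seebach alkylation, in which the chelated alkoxide–enolate dianion is methylated anti to the C3 substituent and so sets C2 (R) beside the pool-derived C3 (R).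

Step 2
Reactants: 2 methyl (2R,3R)-3-hydroxy-2-methylbutanoate
Product: 4 (4R,5R)-5-hydroxy-4-methylhexan-3-one, via Weinreb amide 3 (not isolated)
Conditions: MeNHOMe·HCl, i-PrMgCl, THF, −20 °C; then EtMgBr, 0 °C; aqueous NH4Cl
Reagents that add atoms: ethylmagnesium bromide, CC[Mg]Br; N,O-dimethylhydroxylamine hydrochloride, CNOC.Cl (its atoms stay only in 3)
Why: One-pot Weinreb ketone synthesis, in which MeN(OMe)MgCl converts the ester into amide 3 and the tetrahedral adduct of 3 with EtMgBr survives until work-up, so only one ethyl group adds and the α-centre is not epimerized.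

Step 3
Reactants: 4 (4R,5R)-5-hydroxy-4-methylhexan-3-one
Product: 6 (2Z,4R,5R)-4-methyl-3,5-bis(trimethylsilyloxy)hex-2-ene, via silyl ether 5 (not isolated)
Conditions: Me3SiCl (3.5 equiv), Et3N, THF, 0 °C; then LiN(SiMe3)2 (2.3 equiv), −78 °C; pentane, filtration
Reagents that add atoms: chlorotrimethylsilane, C[Si](C)(C)Cl
Why: O-silylation followed by kinetic enolization at the unhindered ethyl CH2 with in-situ silyl trapping, which for α'-branched ethyl ketones should give the (Z)-enol silane that later places the 3'-methyl equatorial.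

Step 4
Reactants: 7 (4R)-4-benzyl-3-propanoyl-1,3-oxazolidin-2-one; 8 propanal
Product: 9 (4R)-4-benzyl-3-[(2R,3S)-3-hydroxy-2-methylpentanoyl]-1,3-oxazolidin-2-one
Conditions: Bu2BOTf, Et3N, CH2Cl2, 0 °C; 8, −78 to 0 °C; then pH 7 buffer, MeOH, H2O2
Reagents that add atoms: none
Why: Evans syn aldol through the (Z)-boron enolate and a Zimmerman–Traxler chair, which fixes C2 (R), the only centre kept after the next step.

Step 5
Reactants: 9 (4R)-4-benzyl-3-[(2R,3S)-3-hydroxy-2-methylpentanoyl]-1,3-oxazolidin-2-one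
Product: 10 (4R)-4-benzyl-3-[(2R)-2-methyl-3-oxopentanoyl]-1,3-oxazolidin-2-one
Conditions: SO3·pyridine, DMSO, Et3N, CH2Cl2, 0 °C
Reagents that add atoms: none
Why: Parikh–Doering oxidation, mild enough that the C2 centre of the β-ketoimide, shielded from enolization by allylic strain, should be retained.

Step 6
Reactants: 11 methyl (2R)-3-hydroxy-2-methylpropanoate
Product: 12 methyl (2R)-3-[tert-butyl(dimethyl)silyloxy]-2-methylpropanoate
Conditions: t-BuMe2SiCl, imidazole, CH2Cl2, 0 °C to rt
Reagents that add atoms: tert-butyldimethylsilyl chloride, CC(C)(C)[Si](C)(C)Cl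
Why: Standard silylation of the primary alcohol.

Step 7
Reactants: 12 methyl (2R)-3-[tert-butyl(dimethyl)silyloxy]-2-methylpropanoate
Product: 13 (2R)-3-[tert-butyl(dimethyl)silyloxy]-2-methylpropanal
Conditions: i-Bu2AlH, CH2Cl2, −78 °C; Rochelle salt work-up
Reagents that add atoms: none
Why: Partial ester reduction at −78 °C through the stable tetrahedral i-Bu2Al–O hemiacetal, which should give the α-methyl aldehyde without epimerization.

Step 8
Reactants: 10 (4R)-4-benzyl-3-[(2R)-2-methyl-3-oxopentanoyl]-1,3-oxazolidin-2-one; 13 (2R)-3-[tert-butyl(dimethyl)silyloxy]-2-methylpropanal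
Product: 14 (4R)-4-benzyl-3-[(2R,4S,5S,6R)-7-[tert-butyl(dimethyl)silyloxy]-5-hydroxy-2,4,6-trimethyl-3-oxoheptanoyl]-1,3-oxazolidin-2-one
Conditions: (c-C6H11)2BCl, EtNMe2, Et2O, 0 °C; 13, −78 to −20 °C; then MeOH, pH 7 buffer, H2O2, 0 °C
Reagents that add atoms: none
Why: Anti aldol of the (E)-dicyclohexylboron enolate formed only at C4, in which the C2 centre directs the enolate face (2,4-anti, 4,5-anti) and this is matched with Felkin–Anh addition to the (R)-aldehyde, setting C4 (S) and C5 (S) beside C6 (R).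

Step 9
Reactants: 14 (4R)-4-benzyl-3-[(2R,4S,5S,6R)-7-[tert-butyl(dimethyl)silyloxy]-5-hydroxy-2,4,6-trimethyl-3-oxoheptanoyl]-1,3-oxazolidin-2-one
Product: 15 (5S,6S)-6-[(2R)-1-[tert-butyl(dimethyl)silyloxy]propan-2-yl]-4-hydroxy-3,5-dimethyl-5,6-dihydro-2H-pyran-2-one
Conditions: DBU (1.5 equiv), CH2Cl2, 0 °C to rt; aqueous citric acid work-up
Reagents that add atoms: none
Why: Base-induced 6-exo-trig acyl transfer from the imide to the C5 hydroxyl (as in the cyclization of δ-hydroxy-β-keto esters to dihydropyran-2,4-diones), which closes the lactone, releases the auxiliary and removes the no longer needed C2 centre as the enol.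

Step 10
Reactants: 15 (5S,6S)-6-[(2R)-1-[tert-butyl(dimethyl)silyloxy]propan-2-yl]-4-hydroxy-3,5-dimethyl-5,6-dihydro-2H-pyran-2-one
Product: 16 (5S,6S)-4-hydroxy-6-[(2R)-1-hydroxypropan-2-yl]-3,5-dimethyl-5,6-dihydro-2H-pyran-2-one
Conditions: HF·pyridine, pyridine, THF, 0 °C to rt
Reagents that add atoms: none
Why: Fluoride cleavage of the primary silyl ether under buffered conditions that should leave the enolized β-keto lactone untouched.

Step 11
Reactants: 16 (5S,6S)-4-hydroxy-6-[(2R)-1-hydroxypropan-2-yl]-3,5-dimethyl-5,6-dihydro-2H-pyran-2-one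
Product: 17 (2S)-2-[(2R,3S)-4-hydroxy-3,5-dimethyl-6-oxo-3,6-dihydro-2H-pyran-2-yl]propanal
Conditions: Dess–Martin periodinane, CH2Cl2, 0 °C; used crude
Reagents that add atoms: none
Why: Dess–Martin oxidation of the primary alcohol without base, chosen so that the lactone oxygen β to the new aldehyde is not eliminated and the α-centre is not epimerized.

Step 12
Reactants: 17 (2S)-2-[(2R,3S)-4-hydroxy-3,5-dimethyl-6-oxo-3,6-dihydro-2H-pyran-2-yl]propanal
Product: 19 (1S,4R,6S,7S,8R)-8-[tert-butyl(dimethyl)silyloxy]-4,6,7-trimethyl-2-oxabicyclo[2.2.2]octane-3,5-dione, via silyl dienol ether 18 (not isolated)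
Conditions: t-BuMe2SiOTf (2.2 equiv), 2,6-lutidine (1.2 equiv), CH2Cl2, −78 to −20 °C
Reagents that add atoms: tert-butyldimethylsilyl triflate, CC(C)(C)[Si](C)(C)OS(=O)(=O)C(F)(F)F
Why: Silyl triflate-mediated intramolecular Mukaiyama aldol (6-enolendo-exo-trig) in which 18 attacks the silyl-activated aldehyde through C3 on the only face the tether allows (fixing C4), an open antiperiplanar transition state should place the C8 oxygen syn to the lactone bridge and trans to the C7 methyl, and silyl capture makes the aldol irreversible.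

Step 13
Reactants: 19 (1S,4R,6S,7S,8R)-8-[tert-butyl(dimethyl)silyloxy]-4,6,7-trimethyl-2-oxabicyclo[2.2.2]octane-3,5-dione; 6 (2Z,4R,5R)-4-methyl-3,5-bis(trimethylsilyloxy)hex-2-ene
Product: 20 (1S,4R,5R,6S,7S,8R,3'S,5'R,6'R)-8-[tert-butyl(dimethyl)silyloxy]-4,6,7,3',5',6'-hexamethylspiro[2-oxabicyclo[2.2.2]octane-5,2'-oxane]-3,4'-dione
Conditions: Me3SiOTf (0.2 equiv), 2,6-di-tert-butyl-4-methylpyridine (0.1 equiv), CH2Cl2, −78 to −40 °C; Et3N quench
Reagents that add atoms: none
Why: Proposed new method: Me3SiOTf should silylate the C5 ketone of 19, the silyl ether oxygen of 6 should add and (Me3Si)2O should leave to give the C5 oxocarbenium ion, which the tethered (Z)-enol silane captures through C3' before giving up its silyl group to reveal the 4'-ketone. The closest known reaction types are the silyl enol ether Prins cyclization of aldehyde-derived oxocarbenium ions, the silyl triflate-catalysed union of ketones or ketals with silyl ethers and with enol silanes, and Prins spirocyclizations of ketones; their combination on an α-quaternary bicyclic ketone is the unproven part. The oxane closes in the 6-endo-trig mode at the oxocarbenium carbon (6-enolendo for the enol silane) through a chair. The spiro centre C5 is controlled by this chair: the O1'–C6' bond lies syn to C6 and anti to quaternary C4 (away from the bridgehead methyl), so C4 becomes equatorial and C6 axial, and with the 5'- and 6'-methyls equatorial the (4R,5R) chain can reach only the C5 face anti to the C6 methyl, which is also the less hindered face of the bicycle; C3' is controlled by the (Z)-enol silane geometry, which places its methyl equatorial. The step needs reaction at one ketone only (C8 is masked as a silyl ether whose oxygen points away from the reacting face), face selectivity at C5 (tether chair and C6 methyl acting together) and no loss of configuration at C6 or C3' (low temperature, catalytic acid, hindered pyridine as proton trap).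

Step 14
Reactants: 20 (1S,4R,5R,6S,7S,8R,3'S,5'R,6'R)-8-[tert-butyl(dimethyl)silyloxy]-4,6,7,3',5',6'-hexamethylspiro[2-oxabicyclo[2.2.2]octane-5,2'-oxane]-3,4'-dione
Product: 22 (1S,4R,5S,6S,7S,8R,3'R,4'R,5'R,6'R)-8-[tert-butyl(dimethyl)silyloxy]-4,6,7,3',5',6'-hexamethyl-3-oxospiro[2-oxabicyclo[2.2.2]octane-5,2'-oxan]-4'-yl acetate, via lithium alkoxide 21 (not isolated)
Conditions: LiBH(s-Bu)3, THF, −78 °C; then Ac2O, DMAP, −78 °C to rt
Reagents that add atoms: acetic anhydride, CC(=O)OC(C)=O
Why: The bulky hydride should attack the 4'-ketone from the equatorial direction (the axial path is blocked by the axial C6 substituent on C2'), giving the axial alkoxide 21 cis to both flanking methyls, which is acetylated in the same pot while the bridged lactone is not reduced at −78 °C.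

Step 15
Reactants: 22 (1S,4R,5S,6S,7S,8R,3'R,4'R,5'R,6'R)-8-[tert-butyl(dimethyl)silyloxy]-4,6,7,3',5',6'-hexamethyl-3-oxospiro[2-oxabicyclo[2.2.2]octane-5,2'-oxan]-4'-yl acetate
Product: 23 (1S,4R,5S,6S,7R,8R,3'R,4'R,5'R,6'R)-8-hydroxy-4,6,7,3',5',6'-hexamethyl-3-oxospiro[2-oxabicyclo[2.2.2]octane-5,2'-oxan]-4'-yl acetate
Conditions: HF·pyridine, THF, 0 °C to rt
Reagents that add atoms: none
Why: Fluoride cleavage of the hindered secondary silyl ether, to which the acetate, the lactone and the tertiary spiro ether should be stable.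

Step 16
Reactants: 23 (1S,4R,5S,6S,7R,8R,3'R,4'R,5'R,6'R)-8-hydroxy-4,6,7,3',5',6'-hexamethyl-3-oxospiro[2-oxabicyclo[2.2.2]octane-5,2'-oxan]-4'-yl acetate
Product: 24 (1R,4S,5S,6S,7S,3'R,4'R,5'R,6'R)-4,6,7,3',5',6'-hexamethyl-3,8-dioxospiro[2-oxabicyclo[2.2.2]octane-5,2'-oxan]-4'-yl acetate (CNP0257416.1)
Conditions: Dess–Martin periodinane, CH2Cl2, 0 °C to rt
Reagents that add atoms: none
Why: Dess–Martin oxidation of the C8 alcohol under non-basic conditions, so the adjacent C7 centre carried from the Roche ester should not be epimerized.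

**Compound list**

1 | methyl (3R)-3-hydroxybutanoate | COC(=O)C[C@@H](C)O | starting material
2 | methyl (2R,3R)-3-hydroxy-2-methylbutanoate | COC(=O)[C@H](C)[C@@H](C)O | intermediate
3 | (2R,3R)-3-hydroxy-N-methoxy-N,2-dimethylbutanamide (Weinreb amide) | CON(C)C(=O)[C@H](C)[C@@H](C)O | intermediate
4 | (4R,5R)-5-hydroxy-4-methylhexan-3-one | CCC(=O)[C@H](C)[C@@H](C)O | intermediate
5 | (4R,5R)-4-methyl-5-(trimethylsilyloxy)hexan-3-one | CCC(=O)[C@H](C)[C@@H](C)O[Si](C)(C)C | intermediate
6 | (2Z,4R,5R)-4-methyl-3,5-bis(trimethylsilyloxy)hex-2-ene | C/C=C(\O[Si](C)(C)C)[C@H](C)[C@@H](C)O[Si](C)(C)C | intermediate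
7 | (4R)-4-benzyl-3-propanoyl-1,3-oxazolidin-2-one | CCC(=O)N1[C@H](Cc2ccccc2)COC1=O | starting material
8 | propanal | CCC=O | starting material
9 | (4R)-4-benzyl-3-[(2R,3S)-3-hydroxy-2-methylpentanoyl]-1,3-oxazolidin-2-one | CC[C@H](O)[C@@H](C)C(=O)N1[C@H](Cc2ccccc2)COC1=O | intermediate
10 | (4R)-4-benzyl-3-[(2R)-2-methyl-3-oxopentanoyl]-1,3-oxazolidin-2-one | CCC(=O)[C@@H](C)C(=O)N1[C@H](Cc2ccccc2)COC1=O | intermediate
11 | methyl (2R)-3-hydroxy-2-methylpropanoate | COC(=O)[C@H](C)CO | starting material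
12 | methyl (2R)-3-[tert-butyl(dimethyl)silyloxy]-2-methylpropanoate | COC(=O)[C@H](C)CO[Si](C)(C)C(C)(C)C | intermediate
13 | (2R)-3-[tert-butyl(dimethyl)silyloxy]-2-methylpropanal | O=C[C@H](C)CO[Si](C)(C)C(C)(C)C | intermediate
14 | (4R)-4-benzyl-3-[(2R,4S,5S,6R)-7-[tert-butyl(dimethyl)silyloxy]-5-hydroxy-2,4,6-trimethyl-3-oxoheptanoyl]-1,3-oxazolidin-2-one | CC(C)(C)[Si](C)(C)OC[C@@H](C)[C@H](O)[C@H](C)C(=O)[C@@H](C)C(=O)N1[C@H](Cc2ccccc2)COC1=O | intermediate
15 | (5S,6S)-6-[(2R)-1-[tert-butyl(dimethyl)silyloxy]propan-2-yl]-4-hydroxy-3,5-dimethyl-5,6-dihydro-2H-pyran-2-one (enol form of the β-keto-δ-lactone) | CC(C)(C)[Si](C)(C)OC[C@@H](C)[C@@H]1OC(=O)C(C)=C(O)[C@H]1C | intermediate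
16 | (5S,6S)-4-hydroxy-6-[(2R)-1-hydroxypropan-2-yl]-3,5-dimethyl-5,6-dihydro-2H-pyran-2-one | OC[C@@H](C)[C@@H]1OC(=O)C(C)=C(O)[C@H]1C | intermediate
17 | (2S)-2-[(2R,3S)-4-hydroxy-3,5-dimethyl-6-oxo-3,6-dihydro-2H-pyran-2-yl]propanal | O=C[C@@H](C)[C@@H]1OC(=O)C(C)=C(O)[C@H]1C | intermediate
18 | (2S)-2-[(2R,3S)-4-[tert-butyl(dimethyl)silyloxy]-3,5-dimethyl-6-oxo-3,6-dihydro-2H-pyran-2-yl]propanal | O=C[C@@H](C)[C@@H]1OC(=O)C(C)=C(O[Si](C)(C)C(C)(C)C)[C@H]1C | intermediate
19 | (1S,4R,6S,7S,8R)-8-[tert-butyl(dimethyl)silyloxy]-4,6,7-trimethyl-2-oxabicyclo[2.2.2]octane-3,5-dione (silyloxy syn to the lactone bridge, trans to the C7 methyl) | O=C1[C@@H](C)[C@H]2OC(=O)[C@]1(C)[C@H](O[Si](C)(C)C(C)(C)C)[C@H]2C | intermediate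
20 | (1S,4R,5R,6S,7S,8R,3'S,5'R,6'R)-8-[tert-butyl(dimethyl)silyloxy]-4,6,7,3',5',6'-hexamethylspiro[2-oxabicyclo[2.2.2]octane-5,2'-oxane]-3,4'-dione (target framework with 4'-ketone and 8-silyloxy; all shared centres as in the target) | O=C1[C@H](C)[C@@H](C)O[C@@]2([C@@H]1C)[C@@H](C)[C@H]1OC(=O)[C@]2(C)[C@H](O[Si](C)(C)C(C)(C)C)[C@H]1C | intermediate
21 | lithium alkoxide of the axial 4'-alcohol (22 without its acetyl group) | [Li+].[O-][C@@H]1[C@H](C)[C@@H](C)O[C@@]2([C@@H]1C)[C@@H](C)[C@H]1OC(=O)[C@]2(C)[C@H](O[Si](C)(C)C(C)(C)C)[C@H]1C | intermediate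
22 | (1S,4R,5S,6S,7S,8R,3'R,4'R,5'R,6'R)-8-[tert-butyl(dimethyl)silyloxy]-4,6,7,3',5',6'-hexamethyl-3-oxospiro[2-oxabicyclo[2.2.2]octane-5,2'-oxan]-4'-yl acetate (axial acetate) | CC(=O)O[C@@H]1[C@H](C)[C@@H](C)O[C@@]2([C@@H]1C)[C@@H](C)[C@H]1OC(=O)[C@]2(C)[C@H](O[Si](C)(C)C(C)(C)C)[C@H]1C | intermediate
23 | (1S,4R,5S,6S,7R,8R,3'R,4'R,5'R,6'R)-8-hydroxy-4,6,7,3',5',6'-hexamethyl-3-oxospiro[2-oxabicyclo[2.2.2]octane-5,2'-oxan]-4'-yl acetate | CC(=O)O[C@@H]1[C@H](C)[C@@H](C)O[C@@]2([C@@H]1C)[C@@H](C)[C@H]1OC(=O)[C@]2(C)[C@H](O)[C@H]1C | intermediate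
24 | (1R,4S,5S,6S,7S,3'R,4'R,5'R,6'R)-4,6,7,3',5',6'-hexamethyl-3,8-dioxospiro[2-oxabicyclo[2.2.2]octane-5,2'-oxan]-4'-yl acetate (CNP0257416.1) | CC(=O)O[C@@H]1[C@H](C)[C@@H](C)O[C@@]2([C@@H]1C)[C@@H](C)[C@H]1OC(=O)[C@]2(C)C(=O)[C@H]1C | target

**Step count and risks**

Total steps: 16. Longest linear sequence: 11 steps (7 to 24 through steps 4, 5 and 8–16).

Steps most likely to fail:

1. Step 13 (proposed new method). The oxocarbenium ion may form too slowly at the hindered, electron-poor C5 ketone. The silyl hemiketal may fragment by retro-Claisen cleavage of C4–C5. Silyl transfer may outrun C–C closure. Proton loss at C6 may divert the cation to an enol ether. Fallback by known chemistry, setting out from 2 and 19 and returning at 20: ester 2 is silylated (t-BuMe2SiCl, imidazole) to methyl (2R,3R)-3-[tert-butyl(dimethyl)silyloxy]-2-methylbutanoate F1, reduced with i-Bu2AlH at −78 °C to (2R,3R)-3-[tert-butyl(dimethyl)silyloxy]-2-methylbutanal F2, ethylidenated under Takai conditions (CH3CHI2, CrCl2, divalent chromium) to the (E)-alkene silyl ether F3 and desilylated with Bu4NF to (2R,3S,4E)-3-methylhex-4-en-2-ol F4. A classical Prins cyclization of F4 with ketone 19 in CF3CO2H/CH2Cl2 should give, through the same chair, the 4'-epimeric (equatorial) trifluoroacetate F5, with the (E)-alkene placing the 3'-methyl equatorial. Mild methanolysis (NaHCO3, MeOH) would give the equatorial 4'-alcohol F6, and Dess–Martin oxidation would give 20.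

2. Step 12. The aldol equilibrium may be unfavourable before silyl capture. The lactone oxygen may be eliminated β to the aldehyde. The aldehyde may enolize and lose the C7 configuration. Silylation may give the C8 epimer whose oxygen crowds the face needed in step 13. Fallback, setting out from 17 and returning at 19: a reversible, chelate-controlled aldol by soft enolization (MgBr2·OEt2, i-Pr2NEt, CH2Cl2) should settle on the more stable aldol, (1S,4R,6S,7R,8R)-8-hydroxy-4,6,7-trimethyl-2-oxabicyclo[2.2.2]octane-3,5-dione F7, in which the hydroxyl is trans to the C7 methyl. F7 is isolated and silylated separately (t-BuMe2SiOTf, 2,6-lutidine) to 19.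

3. Step 3. Enolization may occur partly at the branched α'-position, or may give E/Z mixtures that would erode the C3' configuration in step 13. Fallback, setting out from 3 (isolated in this variant) and returning at 20: amide 3 is treated with vinylmagnesium bromide to give (4R,5R)-5-hydroxy-4-methylhex-1-en-3-one F8, which is silylated (Me3SiCl, imidazole) to (4R,5R)-4-methyl-5-(trimethylsilyloxy)hex-1-en-3-one F9. Conjugate hydrosilylation of F9 (Et3SiH, RhCl(PPh3)3, monovalent rhodium) through the s-cis enone should give, regio- and stereospecifically, (2Z,4R,5R)-4-methyl-3-(triethylsilyloxy)-5-(trimethylsilyloxy)hex-2-ene F10, which replaces 6 in step 13 to give 20.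

**Further compounds**

F1 | step 13 | methyl (2R,3R)-3-[tert-butyl(dimethyl)silyloxy]-2-methylbutanoate | COC(=O)[C@H](C)[C@@H](C)O[Si](C)(C)C(C)(C)C
F2 | step 13 | (2R,3R)-3-[tert-butyl(dimethyl)silyloxy]-2-methylbutanal | O=C[C@H](C)[C@@H](C)O[Si](C)(C)C(C)(C)C
F3 | step 13 | tert-butyl(dimethyl)silyl ether of (2R,3S,4E)-3-methylhex-4-en-2-ol | C/C=C/[C@H](C)[C@@H](C)O[Si](C)(C)C(C)(C)C
F4 | step 13 | (2R,3S,4E)-3-methylhex-4-en-2-ol | C/C=C/[C@H](C)[C@@H](C)O
F5 | step 13 | 4'-epimeric (equatorial) trifluoroacetate corresponding to 22 (CF3CO2 in place of the axial acetate, all other centres as in 22) | O=C(O[C@H]1[C@H](C)[C@@H](C)O[C@@]2([C@@H]1C)[C@@H](C)[C@H]1OC(=O)[C@]2(C)[C@H](O[Si](C)(C)C(C)(C)C)[C@H]1C)C(F)(F)F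
F6 | step 13 | 4'-epimeric (equatorial) alcohol corresponding to 22 (free equatorial 4'-OH, 8-silyloxy retained) | O[C@H]1[C@H](C)[C@@H](C)O[C@@]2([C@@H]1C)[C@@H](C)[C@H]1OC(=O)[C@]2(C)[C@H](O[Si](C)(C)C(C)(C)C)[C@H]1C
F7 | step 12 | (1S,4R,6S,7R,8R)-8-hydroxy-4,6,7-trimethyl-2-oxabicyclo[2.2.2]octane-3,5-dione | O=C1[C@@H](C)[C@H]2OC(=O)[C@]1(C)[C@H](O)[C@H]2C
F8 | step 3 | (4R,5R)-5-hydroxy-4-methylhex-1-en-3-one | C=CC(=O)[C@H](C)[C@@H](C)O
F9 | step 3 | (4R,5R)-4-methyl-5-(trimethylsilyloxy)hex-1-en-3-one | C=CC(=O)[C@H](C)[C@@H](C)O[Si](C)(C)C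
F10 | step 3 | (2Z,4R,5R)-4-methyl-3-(triethylsilyloxy)-5-(trimethylsilyloxy)hex-2-ene | C/C=C(\O[Si](CC)(CC)CC)[C@H](C)[C@@H](C)O[Si](C)(C)C
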